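**Plan**
- Target: (2S)-5-hydroxy-2-(4-hydroxyphenyl)-6,7-dimethoxy-8-prenylchroman-4-one. Retrosynthetic cuts, in order: the 4'-O–Si bond; C3–C4 of ring C (key cut); the C5 O–CH3 bond; C4–C4a (formyl from DMF); C8–CH2 of the prenyl group; C2=C3 (methylene from titanium); O1–C2 (ester).
- Enabling feature: on ring A the C4 carbonyl is flanked by O1 (on C8a) and by the free C5 hydroxyl. C4 can therefore be a formyl carbon and O1 can carry C2=C3 as a 1-arylvinyl ether, while the C5–OH···O=C4 hydrogen bond turns the formyl C–H toward that alkene.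
- Forward order: ring A (3,4,5-trimethoxyphenol) is dibrominated and joined through O1 to the silylated ring B acid. The ester becomes the C2=C3 enol ether, and the two bromines are replaced in turn by the C8 prenyl group and the C4 formyl group. The C5 methyl ether is cleaved, ring C closes last, and desilylation ends the route.
- Stereochemistry: C2, the only stereocenter, is set in the ring closure by the chiral bisphosphine on rhodium. The methyl ether is cleaved before C2 exists, and the final desilylation is buffered.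

Key step: step 8

Assumption: the sense of induction of DTBM-SEGPHOS cannot be predicted for this new substrate class; the ligand is defined as the enantiomer that leads to (2S). TBS = tert-butyldimethylsilyl; prenyl = 3-methylbut-2-en-1-yl.

**Step 1**
Reactants: 1 3,4,5-trimethoxyphenol
Product: 3 2,6-dibromo-3,4,5-trimethoxyphenol, via monobromide 2 (not isolated)
Conditions: NBS (2.1 equiv), MeCN, 0 °C to rt
Reagents that add atoms: N-bromosuccinimide, O=C1CCC(=O)N1Br
Why: Electrophilic aromatic bromination; the two carbons ortho to the hydroxyl are the only free ring positions and are equivalent, so two equivalents should give the symmetrical dibromide without any regiochemical question.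

**Step 2**
Reactants: 4 4-hydroxybenzoic acid
Product: 6 4-(TBSO)benzoic acid, via silyl ester 5 (not isolated)
Conditions: TBSCl (2.3 equiv), imidazole, DMF, rt; then AcOH/THF/H2O, rt
Reagents that add atoms: tert-butyldimethylsilyl chloride, CC(C)(C)[Si](C)(C)Cl
Why: Standard silylation of phenol and acid, followed by selective hydrolysis of the far more labile silyl ester while the aryl silyl ether stays.

**Step 3**
Reactants: 6 4-(TBSO)benzoic acid; 3 2,6-dibromo-3,4,5-trimethoxyphenol
Product: 8 2,6-dibromo-3,4,5-trimethoxyphenyl 4-(TBSO)benzoate, via acid chloride 7 (not isolated)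
Conditions: (COCl)2, DMF (cat.), CH2Cl2, 0 °C to rt, evaporate; then 3, Et3N, DMAP (cat.), CH2Cl2, 0 °C to rt
Reagents that add atoms: none
Why: Acid chloride formation and DMAP-catalysed O-acylation (nucleophilic acyl substitution) of a hindered but acidic 2,6-dibromophenol, which forms the O1–C2 bond.

**Step 4**
Reactants: 8 2,6-dibromo-3,4,5-trimethoxyphenyl 4-(TBSO)benzoate
Product: 9 tert-butyl{4-[1-(2,6-dibromo-3,4,5-trimethoxyphenoxy)ethenyl]phenoxy}dimethylsilane
Conditions: Cp2TiMe2 (2.5 equiv), toluene, 65 °C, dark; filtration through basic Al2O3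
Reagents that add atoms: dimethyltitanocene Cp2TiMe2, C[Ti+2]C.c1cc[cH-]c1.c1cc[cH-]c1
Why: Petasis methylenation; titanocene methylidene formed on heating converts the aryl ester carbonyl through an oxatitanacyclobutane into the 1,1-disubstituted enol ether (C2=C3) under non-acidic conditions, and the aryl bromides, still free of any carbonyl partner, are inert.

**Step 5**
Reactants: 9 tert-butyl{4-[1-(2,6-dibromo-3,4,5-trimethoxyphenoxy)ethenyl]phenoxy}dimethylsilane; 10 prenyl bromide
Product: 13 tert-butyl(4-{1-[2-bromo-3,4,5-trimethoxy-6-(3-methylbut-2-en-1-yl)phenoxy]ethenyl}phenoxy)dimethylsilane, via aryllithium 11 (not isolated), via arylcopper 12 (not isolated)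
Conditions: n-BuLi (1.05 equiv), THF, −78 °C; CuBr·SMe2 (1.1 equiv), −78 to −40 °C; 10 (1.5 equiv), −40 to 0 °C
Reagents that add atoms: none
Why: Bromine–lithium exchange on the symmetrical dibromide should stop after one exchange because the electron-rich aryllithium resists a second one, and the derived arylcopper attacks prenyl bromide at its primary carbon (copper-mediated allylic substitution), the standard way to prenylate an arene.

**Step 6**
Reactants: 13 tert-butyl(4-{1-[2-bromo-3,4,5-trimethoxy-6-(3-methylbut-2-en-1-yl)phenoxy]ethenyl}phenoxy)dimethylsilane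
Product: 16 2-[(1-{4-[(tert-butyldimethylsilyl)oxy]phenyl}ethenyl)oxy]-4,5,6-trimethoxy-3-(3-methylbut-2-en-1-yl)benzaldehyde, via aryllithium 14 (not isolated), via lithium hemiaminal alkoxide 15 (not isolated)
Conditions: n-BuLi (1.1 equiv), THF, −78 °C; DMF (3 equiv), −78 to 0 °C; pH 7 phosphate buffer
Reagents that add atoms: N,N-dimethylformamide, CN(C)C=O
Why: Second bromine–lithium exchange and Bouveault-type formylation with DMF install C4; the enol ether, silyl ether and prenyl group do not react with n-BuLi at −78 °C, and the neutral quench spares the enol ether.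

**Step 7**
Reactants: 16 2-[(1-{4-[(tert-butyldimethylsilyl)oxy]phenyl}ethenyl)oxy]-4,5,6-trimethoxy-3-(3-methylbut-2-en-1-yl)benzaldehyde
Product: 18 6-hydroxy-2-[(1-{4-[(tert-butyldimethylsilyl)oxy]phenyl}ethenyl)oxy]-4,5-dimethoxy-3-(3-methylbut-2-en-1-yl)benzaldehyde, via magnesium phenoxide 17 (not isolated)
Conditions: MgI2·OEt2 (2 equiv), toluene/Et2O, 50 °C; aq. NH4Cl
Reagents that add atoms: none
Why: Chelation-controlled ether cleavage, in which magnesium binds the formyl oxygen and the neighbouring methoxy oxygen and iodide removes only that methyl group by SN2; this mild Lewis acid is chosen over BCl3 because a strong one would drive the enol ether onto the aldehyde, and the cleavage is placed before C2 exists so that no Lewis acid meets the benzylic C2–O1 stereocenter.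

**Step 8**
Reactants: 18 6-hydroxy-2-[(1-{4-[(tert-butyldimethylsilyl)oxy]phenyl}ethenyl)oxy]-4,5-dimethoxy-3-(3-methylbut-2-en-1-yl)benzaldehyde
Product: 19 (2S)-2-{4-[(tert-butyldimethylsilyl)oxy]phenyl}-5-hydroxy-6,7-dimethoxy-8-(3-methylbut-2-en-1-yl)-2,3-dihydro-4H-chromen-4-one
Conditions: [Rh(cod)Cl]2 (2.5 mol %), DTBM-SEGPHOS (5.5 mol %, antipode giving 2S), NaB[3,5-(CF3)2C6H3]4 (5 mol %), 1,4-dioxane, 60 °C
Reagents that add atoms: none
Why: Proposed new method: a cationic bisphosphine complex of monovalent rhodium binds the C2=C3 enol ether and adds oxidatively into the formyl C4–H bond, which the C5–OH···O=C4 hydrogen bond keeps turned toward O1; the acyl hydride of trivalent rhodium then passes hydride to C2, the carbon bearing O1 and the aryl group, and the seven-membered acyl alkyl rhodacycle with a primary Rh–C3 bond eliminates reductively to form C3–C4. The closest known reaction type is the rhodium-catalysed enantioselective intramolecular hydroacylation of 1,1-disubstituted alkenes placed ortho to an aryl aldehyde, which has not been shown for an O-linked 1-arylvinyl ether. Ring C closes in the 6-endo-trig mode. C2 is the only new stereocenter and is under ligand control: the chiral bisphosphine selects the alkene face that receives hydride or, if insertion is reversible, selects between the two diastereomeric rhodacycles at reductive elimination. The step needs hydride delivery to C2 and not to C3, which is secured because the other regiochemistry would require reductive elimination from a tertiary alkyl rhodium to a quaternary 2-aryl-2-methylbenzofuran-3-one. It must also outrun decarbonylation and ignore the prenyl group: an ortho hydroxyl is known from salicylaldehyde hydroacylations to hold back decarbonylation by O-coordination, the non-basic medium keeps that contact reversible (a lasting five-membered O,C-chelate would hold rhodium on the C5 side of C4, out of reach of C3), and the trisubstituted prenyl alkene binds too weakly to compete.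

**Step 9**
Reactants: 19 (2S)-2-{4-[(tert-butyldimethylsilyl)oxy]phenyl}-5-hydroxy-6,7-dimethoxy-8-(3-methylbut-2-en-1-yl)-2,3-dihydro-4H-chromen-4-one
Product: 20 (2S)-5-hydroxy-2-(4-hydroxyphenyl)-6,7-dimethoxy-8-(3-methylbut-2-en-1-yl)-2,3-dihydro-4H-chromen-4-one
Conditions: Bu4NF (1.2 equiv), AcOH (1.5 equiv), THF, 0 °C
Reagents that add atoms: none
Why: Fluoride cleavage of the aryl silyl ether, buffered with acetic acid so that no 4'-phenoxide forms that could open ring C to the chalcone and racemise C2; the stereocenter is not touched.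

**Compound list**
1 | 3,4,5-trimethoxyphenol | COc1cc(O)cc(OC)c1OC | starting material
2 | 2-bromo-3,4,5-trimethoxyphenol | COc1cc(O)c(Br)c(OC)c1OC | intermediate (not isolated)
3 | 2,6-dibromo-3,4,5-trimethoxyphenol | COc1c(OC)c(Br)c(O)c(Br)c1OC | intermediate
4 | 4-hydroxybenzoic acid | O=C(O)c1ccc(O)cc1 | starting material
5 | tert-butyldimethylsilyl 4-[(tert-butyldimethylsilyl)oxy]benzoate | CC(C)(C)[Si](C)(C)OC(=O)c1ccc(O[Si](C)(C)C(C)(C)C)cc1 | intermediate (not isolated)
6 | 4-[(tert-butyldimethylsilyl)oxy]benzoic acid | O=C(O)c1ccc(O[Si](C)(C)C(C)(C)C)cc1 | intermediate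
7 | 4-[(tert-butyldimethylsilyl)oxy]benzoyl chloride | O=C(Cl)c1ccc(O[Si](C)(C)C(C)(C)C)cc1 | intermediate (not isolated)
8 | 2,6-dibromo-3,4,5-trimethoxyphenyl 4-[(tert-butyldimethylsilyl)oxy]benzoate | COc1c(OC)c(Br)c(OC(=O)c2ccc(O[Si](C)(C)C(C)(C)C)cc2)c(Br)c1OC | intermediate
9 | tert-butyl{4-[1-(2,6-dibromo-3,4,5-trimethoxyphenoxy)ethenyl]phenoxy}dimethylsilane | COc1c(OC)c(Br)c(OC(=C)c2ccc(O[Si](C)(C)C(C)(C)C)cc2)c(Br)c1OC | intermediate
10 | prenyl bromide (1-bromo-3-methylbut-2-ene) | CC(C)=CCBr | starting material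
11 | {3-bromo-2-[(1-{4-[(tert-butyldimethylsilyl)oxy]phenyl}ethenyl)oxy]-4,5,6-trimethoxyphenyl}lithium | COc1c(OC)c(Br)c(OC(=C)c2ccc(O[Si](C)(C)C(C)(C)C)cc2)c([Li])c1OC | intermediate (not isolated)
12 | {3-bromo-2-[(1-{4-[(tert-butyldimethylsilyl)oxy]phenyl}ethenyl)oxy]-4,5,6-trimethoxyphenyl}copper | COc1c(OC)c(Br)c(OC(=C)c2ccc(O[Si](C)(C)C(C)(C)C)cc2)c([Cu])c1OC | intermediate (not isolated)
13 | tert-butyl(4-{1-[2-bromo-3,4,5-trimethoxy-6-(3-methylbut-2-en-1-yl)phenoxy]ethenyl}phenoxy)dimethylsilane | COc1c(OC)c(Br)c(OC(=C)c2ccc(O[Si](C)(C)C(C)(C)C)cc2)c(CC=C(C)C)c1OC | intermediate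
14 | {2-[(1-{4-[(tert-butyldimethylsilyl)oxy]phenyl}ethenyl)oxy]-4,5,6-trimethoxy-3-(3-methylbut-2-en-1-yl)phenyl}lithium | COc1c(OC)c([Li])c(OC(=C)c2ccc(O[Si](C)(C)C(C)(C)C)cc2)c(CC=C(C)C)c1OC | intermediate (not isolated)
15 | lithium (dimethylamino){2-[(1-{4-[(tert-butyldimethylsilyl)oxy]phenyl}ethenyl)oxy]-4,5,6-trimethoxy-3-(3-methylbut-2-en-1-yl)phenyl}methanolate | COc1c(OC)c(C(O[Li])N(C)C)c(OC(=C)c2ccc(O[Si](C)(C)C(C)(C)C)cc2)c(CC=C(C)C)c1OC | intermediate (not isolated)
16 | 2-[(1-{4-[(tert-butyldimethylsilyl)oxy]phenyl}ethenyl)oxy]-4,5,6-trimethoxy-3-(3-methylbut-2-en-1-yl)benzaldehyde | COc1c(OC)c(C=O)c(OC(=C)c2ccc(O[Si](C)(C)C(C)(C)C)cc2)c(CC=C(C)C)c1OC | intermediate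
17 | iodomagnesium phenoxide of 18 (O–Mg–I on the oxygen ortho to the formyl group) | COc1c(O[Mg]I)c(C=O)c(OC(=C)c2ccc(O[Si](C)(C)C(C)(C)C)cc2)c(CC=C(C)C)c1OC | intermediate (not isolated)
18 | 6-hydroxy-2-[(1-{4-[(tert-butyldimethylsilyl)oxy]phenyl}ethenyl)oxy]-4,5-dimethoxy-3-(3-methylbut-2-en-1-yl)benzaldehyde | COc1c(O)c(C=O)c(OC(=C)c2ccc(O[Si](C)(C)C(C)(C)C)cc2)c(CC=C(C)C)c1OC | intermediate (key-step precursor)
19 | (2S)-2-{4-[(tert-butyldimethylsilyl)oxy]phenyl}-5-hydroxy-6,7-dimethoxy-8-(3-methylbut-2-en-1-yl)-2,3-dihydro-4H-chromen-4-one | COc1c(O)c2c(c(CC=C(C)C)c1OC)O[C@H](c1ccc(O[Si](C)(C)C(C)(C)C)cc1)CC2=O | intermediate (key-step product)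
20 | (2S)-5-hydroxy-2-(4-hydroxyphenyl)-6,7-dimethoxy-8-(3-methylbut-2-en-1-yl)-2,3-dihydro-4H-chromen-4-one | COc1c(O)c2c(c(CC=C(C)C)c1OC)O[C@H](c1ccc(O)cc1)CC2=O | target

**Step count**
Total: 9 steps. Longest linear sequence: 8 steps (steps 1 and 3–9 from 3,4,5-trimethoxyphenol; steps 2–9 from 4-hydroxybenzoic acid are equally long).

**Steps most likely to fail**

1. Step 8 (proposed new method). The acyl rhodium hydride may decarbonylate, hydride may go to C3 with five-ring closure, the facial selectivity may be low, or the catalyst may be held as a phenoxide chelate or arene complex. The fallback uses known chemistry, sets out from 13 and returns at 19. It gives up the ring B carbons already attached and brings them back as a boronic acid.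
   - Bromine–lithium exchange on 13 as in step 6 and trapping with N-methoxy-N-methylacetamide should give the aryl methyl ketone F1.
   - Pyridinium p-toluenesulfonate in wet acetone hydrolyses the enol ether to 1-[2-hydroxy-4,5,6-trimethoxy-3-(3-methylbut-2-en-1-yl)phenyl]ethanone F2.
   - DMF dimethyl acetal gives the enaminone F3, which closes under mild acid (AcOH, toluene, warm) to 5,6,7-trimethoxy-8-prenylchromone F4.
   - BCl3 (CH2Cl2, −78 °C) cleaves the methyl ether next to the carbonyl, before any stereocenter exists, to give 5-hydroxy-6,7-dimethoxy-8-prenylchromone F5.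
   - Asymmetric conjugate addition of [4-(tert-butyldimethylsilyloxy)phenyl]boronic acid with Pd(OCOCF3)2 and the t-BuPyOx enantiomer that leads to (2S) then gives 19.

2. Step 7. The Lewis acid may trigger addition of the enol ether to the chelated aldehyde (Prins-type closure toward a flavylium salt), or the enol ether may be hydrolysed, in competition with the SN2 demethylation. The fallback changes the order of events, sets out from 16 and returns at 19. Ring C is closed on the methyl ether under the conditions of step 8 to give the (2S)-5-O-methyl flavanone F6. The methyl ether next to the C4 carbonyl is then cleaved with BCl3 (CH2Cl2, −78 °C), the classical selective 5-O-demethylation of flavanones. No enol ether is present by then, but the optical purity of 19 would have to be checked because a Lewis acid can open ring C.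

3. Step 5. Both bromines may exchange, the aryllithium may be protonated, or allylic attack may occur at the tertiary end of prenyl bromide. The fallback installs the prenyl group at the phenol stage, sets out from 2 (isolated by running step 1 with one equivalent of NBS) and returns at 13. The sodium phenoxide of 2 (NaH, toluene) is C-alkylated with 10 at its free ortho carbon, a classical phenoxide ortho-prenylation in a non-polar solvent, to give 2-bromo-3,4,5-trimethoxy-6-(3-methylbut-2-en-1-yl)phenol F7. Acylation with 7 as in step 3 gives the aryl ester F8, and Petasis methylenation as in step 4 gives 13.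

**Further compounds**
F1 | step 8 | 1-{2-[(1-{4-[(tert-butyldimethylsilyl)oxy]phenyl}ethenyl)oxy]-4,5,6-trimethoxy-3-(3-methylbut-2-en-1-yl)phenyl}ethanone | COc1c(OC)c(C(C)=O)c(OC(=C)c2ccc(O[Si](C)(C)C(C)(C)C)cc2)c(CC=C(C)C)c1OC
F2 | step 8 | 1-[2-hydroxy-4,5,6-trimethoxy-3-(3-methylbut-2-en-1-yl)phenyl]ethanone | COc1c(OC)c(C(C)=O)c(O)c(CC=C(C)C)c1OC
F3 | step 8 | (E)-3-(dimethylamino)-1-[2-hydroxy-4,5,6-trimethoxy-3-(3-methylbut-2-en-1-yl)phenyl]prop-2-en-1-one | COc1c(OC)c(C(=O)/C=C/N(C)C)c(O)c(CC=C(C)C)c1OC
F4 | step 8 | 5,6,7-trimethoxy-8-(3-methylbut-2-en-1-yl)-4H-chromen-4-one | COc1c(OC)c2c(=O)ccoc2c(CC=C(C)C)c1OC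
F5 | step 8 | 5-hydroxy-6,7-dimethoxy-8-(3-methylbut-2-en-1-yl)-4H-chromen-4-one | COc1c(O)c2c(=O)ccoc2c(CC=C(C)C)c1OC
F6 | step 7 | (2S)-2-{4-[(tert-butyldimethylsilyl)oxy]phenyl}-5,6,7-trimethoxy-8-(3-methylbut-2-en-1-yl)-2,3-dihydro-4H-chromen-4-one | COc1c(OC)c2c(c(CC=C(C)C)c1OC)O[C@H](c1ccc(O[Si](C)(C)C(C)(C)C)cc1)CC2=O
F7 | step 5 | 2-bromo-3,4,5-trimethoxy-6-(3-methylbut-2-en-1-yl)phenol | COc1c(OC)c(Br)c(O)c(CC=C(C)C)c1OC
F8 | step 5 | 2-bromo-3,4,5-trimethoxy-6-(3-methylbut-2-en-1-yl)phenyl 4-[(tert-butyldimethylsilyl)oxy]benzoate | COc1c(OC)c(Br)c(OC(=O)c2ccc(O[Si](C)(C)C(C)(C)C)cc2)c(CC=C(C)C)c1OC
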